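## Analysis of the target

- **Skeleton.** Target 22 (C24H18O12) consists of two naphthalene bicycles joined through one oxygen atom.
- **Quinone half.** Ring A is C1–C4/C4a/C8a and ring B is the benzenoid ring. This half is a 3-ethyl-5,7,8-trihydroxy-1,4-naphthoquinone that carries the bridging oxygen O2 on C2.
- **Trione half.** Ring C is C1′–C4′/C4a′/C8a′ and ring D is benzenoid. This half is a 3′-ethyl-5′,7′,8′-trihydroxynaphthalene-1′,2′,4′-trione.
- **Stereocentre.** The only one is C3′ in ring C, a fully substituted carbon bearing O2, ethyl, C2′=O and C4′=O. The priorities are O2 > C2′ > C4′ > ethyl, because C2′ leads on to the oxygen-bearing C1′ whereas C4′ leads on to the all-carbon C4a′. This makes it (S).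
- **Feature that decides the strategy.** It is the O2–C3′ bond read together with the oxidation levels. Both halves have the same carbon skeleton, the same ethyl position and the same oxygen pattern (1,2,4,5,7,8). Target 22 is therefore two molecules of one hydroxyquinone minus two hydrogen atoms, with ring A at the quinone level and ring C two electrons higher.
- **Polarity.** The bond joins the enol oxygen O2 and the enol carbon C3 of that hydroxyquinone. Both are nucleophilic, so it is a union of like polarity at a hindered carbon flanked by two carbonyl groups, with no neighbouring stereocentre to relay chirality.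
- **Sensitive groups.**
  - The C1′/C2′ diketone undergoes hydration, base-induced acyl shift with ring contraction, and peracid cleavage.
  - The bridge is at once a vinylogous ester at C2 and a leaving group α to two ketones at C3′. Nucleophiles and any two-electron reductant therefore split 22 back into its halves.
- **Competing site.** Rings A/B form a tautomerising naphthazarin, and O7–H is a second acidic hydroxyl with a free neighbouring position, C6. This would compete in any oxidative bond formation.

## Retrosynthetic reasoning

**22 ⇒ 21.** The six phenolic O–H bonds are traced back to benzyl ethers. Full protection of rings B and D freezes the naphthazarin tautomerism, so O2–H is the only acidic hydroxyl and C3 the only nucleophilic carbon in the monomer. Benzyl is chosen because it can leave under a boron Lewis acid with an arene cation trap at low temperature. Reductive or basic deprotection would destroy the bridge or ring C.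

**21 ⇒ 16 + 16 (through 20, reagent 19).**
- **The cut.** The O2–C3′ bond is cut in the oxidative sense, which halves the molecule into two copies of the achiral hydroxyquinone 16.
- **What the forward step must do.** It has to form the tertiary ether, raise ring C to the trione level and set C3′, all in one two-electron event.
- **Why iodine.** A trivalent iodine centre carries exactly two exchangeable oxygen ligands. This matches the 2:1 stoichiometry of a homodimerisation, so both halves can be collected on the chiral reagent 19 as 20 and coupled inside its chiral pocket.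
- **What is gained.** No second monomer derivative is needed, and there is no step in which a tertiary alkoxide next to a diketone has to survive base.

**19 ⇒ 17.** The chiral oxidant comes from the commercial C2-symmetric iodoarene 17 by oxidation and ligand exchange. Compound 17 is returned by the key step.

**16 ⇒ 14.** The C2–OH is masked as the vinylogous methyl ester 14, which hydroxide opens without touching the aryl benzyl ethers.

**14 ⇒ 11 (through 12 and 13).** Ring A is cut at C1–C8a and traced to the four-membered ring of 11.
- **Forward reaction.** It is a thermal 4π opening followed by 6π closure and then dehydrogenation.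
- **Regiochemical lock.** The substituent order around the cyclobutenone (C=O, OMe, Et, C(OH)Ar) is copied onto C1–C4, and the aryl group has only one free ortho position. The 2-oxy-3-ethyl-5,7,8 pattern is therefore fixed without any selectivity question in the ring-forming step.

**11 ⇒ 7 ⇒ 3 + 4.** The aryl–C4 and ethyl–C3 bonds are cut, so both carbon groups are delivered as carbanions to squarate 4.
- **Order of addition.** The aryl group goes in first, followed by a silyl cap. The ethyl group goes in second with a 1,3-carbonyl transposition, which places ethyl next to the aryl carbinol carbon.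
- **Why not the reverse.** The reverse order would deliver the aryl group to the carbonyl next to the methoxy-bearing carbon and end in the 5,6,8-oxygenated regioisomer.

**3 ⇒ 2 ⇒ 1.** The arene is the tribenzyl ether of the commercial triol 1. It is brominated at the one position that is doubly activated and not flanked by two ether groups.

## Alternatives that were turned down

**Alternative 1:** (the textbook one) cut the sp2 C2–O2 bond.
- **Forward key step.** Asymmetric α-hydroxylation of 16 gives the tertiary ketol A1. Its alkoxide then undergoes addition–elimination on the chloroquinone A2 to give 21.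
- **Why it was turned down.**
  - The alkoxide of A1 sits on a fully substituted carbon between two carbonyl groups, so it is a weak and hindered nucleophile.
  - Once deprotonated, it is set up for acyl shift with ring contraction (the first stage of the Hooker-type degradation) and for retro-Claisen opening.
  - C2 of A2 is itself flanked by ethyl and by a carbonyl that has a peri benzyloxy group.
  - Two different derivatives of 16 are needed, and the new stereocentre has to survive base.

**Alternative 2:** cut the same O2–C3′ bond in the polar, enantioconvergent sense.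
- **Forward key step.** The racemic tertiary chloride A3, obtained from 16 by chlorination, is substituted by the anion of 16 under a chiral phase-transfer or chiral copper photocatalyst.
- **Why it was turned down.**
  - Back-side displacement is impossible at C3′.
  - Ionisation would place a cation between two carbonyl groups.
  - The most likely event is attack on chlorine, which only passes the halogen between two identical enolates.
  - Radical enantioconvergent couplings of this kind are established for nitrogen and carbon nucleophiles, not for vinylogous carboxylates.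
  - The route gains a step and loses no risk.

**Alternative 3:** cut C3′–CH2CH3.
- **Forward key step.** Enantioselective C-ethylation of the enol A4, the bridged dimer lacking one ethyl group, gives 21.
- **Why it was turned down.**
  - Hydroxyquinone anions are alkylated by unactivated alkyl halides mainly on oxygen.
  - C3′ bearing an aryloxy-type substituent is still less nucleophilic.
  - A4 is an unsymmetrical ether of two different quinones. It would require two monomer syntheses and the same difficult ether bond, so nothing is simplified.

Key step: step 8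

Assumption: the sense of induction of 19 cannot be derived with certainty. The enantiomer of 17, and hence of 19, that gives the (S) product is meant.

## Route

Step 1
Reactants: 1 benzene-1,2,4-triol
Product: 2 1,2,4-tris(benzyloxy)benzene
Conditions: BnBr, K2CO3, degassed DMF, N2, 60 °C
Reagents that add atoms: benzyl bromide, BrCc1ccccc1
Why: Threefold Williamson ether synthesis. Exclusion of air prevents autoxidation of the triol under base.

Step 2
Reactants: 2 1,2,4-tris(benzyloxy)benzene
Product: 3 1,2,4-tris(benzyloxy)-5-bromobenzene
Conditions: NBS, MeCN, 0 °C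
Reagents that add atoms: N-bromosuccinimide, O=C1CCC(=O)N1Br
Why: Electrophilic aromatic bromination. C5 is para to one ether oxygen and ortho to another, and unlike C3 it is not wedged between two ether groups, so monobromination should occur there.

Step 3
Reactants: 3 1,2,4-tris(benzyloxy)-5-bromobenzene; 4 dimethyl squarate
Product: 7 4-[2,4,5-tris(benzyloxy)phenyl]-2,3-dimethoxy-4-(trimethylsilyloxy)cyclobut-2-en-1-one (racemic), via aryllithium 5 (not isolated), via lithium alkoxide 6 (not isolated)
Conditions: n-BuLi, THF, −78 °C; 4, −78 °C; Me3SiCl, −78 to 0 °C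
Reagents that add atoms: chlorotrimethylsilane, C[Si](C)(C)Cl
Why: Bromine–lithium exchange outruns benzylic deprotonation at −78 °C, and the aryllithium adds 1,2 to one of the two equivalent carbonyl groups of 4 (standard squarate chemistry). The alkoxide is capped in the flask. The new stereocentre is racemic and is destroyed in step 5.

Step 4
Reactants: 7 4-[2,4,5-tris(benzyloxy)phenyl]-2,3-dimethoxy-4-(trimethylsilyloxy)cyclobut-2-en-1-one
Product: 11 4-[2,4,5-tris(benzyloxy)phenyl]-3-ethyl-4-hydroxy-2-methoxycyclobut-2-en-1-one (racemic), via lithium alkoxide 8 (not isolated), via trifluoroacetate 9 (not isolated), via silyl ether 10 (not isolated)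
Conditions: EtLi, THF, −78 °C; (CF3CO)2O, −78 °C; H2O–THF, 0 °C; then dilute HCl, 0 °C
Reagents that add atoms: ethyllithium, [Li]CC; water, O
Why: 1,2-Addition to the remaining carbonyl is followed by selective acylation of the new alkoxide, ionisation assisted by the methoxy group at the far allylic terminus, and hydrolysis, which is the 1,3-carbonyl transposition used in cyclobutenone syntheses for Moore rearrangements. Only the trifluoroacetate is a leaving group at −78 °C, so the silyloxy-bearing carbon is kept. Dilute acid then removes the silyl group.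

Step 5
Reactants: 11 4-[2,4,5-tris(benzyloxy)phenyl]-3-ethyl-4-hydroxy-2-methoxycyclobut-2-en-1-one
Product: 14 5,7,8-tris(benzyloxy)-3-ethyl-2-methoxynaphthalene-1,4-dione, via vinylketene 12 (not isolated), via hydroquinone 13 (not isolated)
Conditions: degassed p-xylene, 138 °C; cool; Ag2O, rt
Reagents that add atoms: none
Why: Moore rearrangement: conrotatory 4π opening with the hydroxyl rotating outward turns the aryl group towards the ketene. 6π closure on the only free ortho carbon followed by tautomerisation gives 13. Ag2O dehydrogenates 13 to the quinone.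

Step 6
Reactants: 14 5,7,8-tris(benzyloxy)-3-ethyl-2-methoxynaphthalene-1,4-dione
Product: 16 5,7,8-tris(benzyloxy)-3-ethyl-2-hydroxynaphthalene-1,4-dione, via sodium salt 15 (not isolated)
Conditions: aq. NaOH, THF–MeOH, N2, rt to 40 °C; then 1 M HCl
Reagents that add atoms: sodium hydroxide, [Na+].[OH-]
Why: The C2 methoxy group is a vinylogous methyl ester and is exchanged by addition–elimination of hydroxide, while the aryl benzyl ethers are inert. Peroxide-free conditions avoid Hooker-type degradation of the ethyl chain.

Step 7
Reactants: 17 2,2′-[(2-iodobenzene-1,3-diyl)bis(oxy)]bis[N-(2,4,6-trimethylphenyl)propanamide] (C2-symmetric, enantiopure)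
Product: 19 bis(trifluoroacetoxy)-λ3-iodane of 17, via diacetate 18 (not isolated)
Conditions: CH3CO3H in AcOH, rt; evaporate; CF3CO2H, CH2Cl2, 0 °C; evaporate
Reagents that add atoms: trifluoroacetic acid, OC(=O)C(F)(F)F
Why: Peracid oxidation of an iodoarene to its (diacetoxyiodo)arene is followed by ligand exchange with the stronger acid, driven by evaporation of acetic acid, as in the conversion of PhI(OAc)2 into PhI(OCOCF3)2. The lactamide stereocentres are not involved.

Step 8
Reactants: 16 5,7,8-tris(benzyloxy)-3-ethyl-2-hydroxynaphthalene-1,4-dione (two molecules); 19 bis(trifluoroacetoxy)-λ3-iodane of 17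
Product: 21 (3S)-5,7,8-tris(benzyloxy)-3-ethyl-3-{[5,7,8-tris(benzyloxy)-3-ethyl-1,4-dioxo-1,4-dihydronaphthalen-2-yl]oxy}naphthalene-1,2,4(3H)-trione, via bis(quinonyloxy)iodane 20 (not isolated)
Conditions: 19 (0.5 equiv, the enantiomer that gives (3S)-21), powdered 4 Å molecular sieves, CH2Cl2, −78 to −40 °C, dark
Reagents that add atoms: none
Why: Proposed new method: both trifluoroacetate ligands of 19 should be exchanged for the acidic O2–H of two molecules of 16, since the more basic oxygen ligand binds trivalent iodine more strongly, giving 20 with both halves of the target on one iodine atom. One quinonate then loosens into a contact ion pair held by an amide N–H of a lactamide arm, and its O2 attacks C3 of the ligand still bound through O2 while 17 leaves as monovalent iodine (SN2′-type reductive displacement); this forms the O2–C3′ bond, turns C2′–O into the C2′ carbonyl and raises ring C to the trione level in one two-electron event. The closest known reaction types are the Kita-type oxidative dearomatising spirolactonisation of 1-naphthols with chiral iodoarenes, the α-acyloxylation of 1,3-dicarbonyl compounds by trivalent iodine and the racemic PbO2 dimerisation of 3-alkyl-2-hydroxy-1,4-naphthoquinones, and what is new is the intermolecular vinylogous-acid nucleophile on a hydroxyquinone under reagent control. No ring is closed: two identical bicycles are joined through one C–O bond. The stereocentre C3′ is controlled by the C2-symmetric reagent, whose two lactamide arms fold over the iodine–oxygen bonds by N–H···O hydrogen bonding so that a mesityl group covers one face of C3 of the bound ligand and the second quinonate is delivered to the open face. The substrate enforces the associative path that chirality transfer needs, because a cation at C3′ between C2′=O and C4′=O is not viable, and low temperature and darkness suppress iodine–oxygen homolysis. Site selectivity rests on the benzyl ethers (only O2–H can bind iodine and only C3 can be attacked), on the fact that C3–C3′ coupling would join two fully substituted carbons, and on O4 being shielded by the peri O5 benzyl group and leading only to a less stable ortho-quinone. Chemoselectivity rests on trifluoroacetate being too poor a nucleophile to compete, on sieves removing water, on the absence of any peracid that could cleave the C1′–C2′ diketone, and on 21 having no enolic hydroxyl left, so that oxidation stops.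

Step 9
Reactants: 21 (3S)-hexabenzyl ether
Product: 22 (3S)-3-ethyl-3-[(3-ethyl-5,7,8-trihydroxy-1,4-dioxo-1,4-dihydronaphthalen-2-yl)oxy]-5,7,8-trihydroxynaphthalene-1,2,4(3H)-trione
Conditions: BCl3, C6HMe5, CH2Cl2, −78 °C; then H2O–THF, −78 to 0 °C
Reagents that add atoms: none
Why: This is the known debenzylation of aryl benzyl ethers by BCl3 with pentamethylbenzene as a non-Lewis-basic benzyl cation trap, and the four peri ethers are further activated by chelation to the neighbouring carbonyl groups. The conditions are neither reductive nor basic, and ionisation at C3′ is disfavoured by its two carbonyl neighbours, so the bridge, the diketone and the configuration should be kept.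

## Compound list

1 | benzene-1,2,4-triol | Oc1ccc(O)c(O)c1 | starting material
2 | 1,2,4-tris(benzyloxy)benzene | c1ccccc1COc1ccc(OCc2ccccc2)c(OCc2ccccc2)c1 | intermediate
3 | 1,2,4-tris(benzyloxy)-5-bromobenzene | Brc1cc(OCc2ccccc2)c(OCc2ccccc2)cc1OCc1ccccc1 | intermediate
4 | dimethyl squarate (3,4-dimethoxycyclobut-3-ene-1,2-dione) | COC1=C(OC)C(=O)C1=O | starting material
5 | 2,4,5-tris(benzyloxy)phenyllithium | [Li]c1cc(OCc2ccccc2)c(OCc2ccccc2)cc1OCc1ccccc1 | intermediate
6 | lithium 1-[2,4,5-tris(benzyloxy)phenyl]-2,3-dimethoxy-4-oxocyclobut-2-en-1-olate (racemic) | COC1=C(OC)C([O-])(c2cc(OCc3ccccc3)c(OCc3ccccc3)cc2OCc2ccccc2)C1=O.[Li+] | intermediate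
7 | 4-[2,4,5-tris(benzyloxy)phenyl]-2,3-dimethoxy-4-(trimethylsilyloxy)cyclobut-2-en-1-one (racemic) | COC1=C(OC)C(O[Si](C)(C)C)(c2cc(OCc3ccccc3)c(OCc3ccccc3)cc2OCc2ccccc2)C1=O | intermediate
8 | lithium 4-[2,4,5-tris(benzyloxy)phenyl]-1-ethyl-2,3-dimethoxy-4-(trimethylsilyloxy)cyclobut-2-en-1-olate (racemic, diastereomer mixture) | CCC1([O-])C(OC)=C(OC)C1(O[Si](C)(C)C)c1cc(OCc2ccccc2)c(OCc2ccccc2)cc1OCc1ccccc1.[Li+] | intermediate
9 | 4-[2,4,5-tris(benzyloxy)phenyl]-1-ethyl-2,3-dimethoxy-4-(trimethylsilyloxy)cyclobut-2-en-1-yl trifluoroacetate (racemic, diastereomer mixture) | CCC1(OC(=O)C(F)(F)F)C(OC)=C(OC)C1(O[Si](C)(C)C)c1cc(OCc2ccccc2)c(OCc2ccccc2)cc1OCc1ccccc1 | intermediate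
10 | 4-[2,4,5-tris(benzyloxy)phenyl]-3-ethyl-2-methoxy-4-(trimethylsilyloxy)cyclobut-2-en-1-one (racemic) | CCC1=C(OC)C(=O)C1(O[Si](C)(C)C)c1cc(OCc2ccccc2)c(OCc2ccccc2)cc1OCc1ccccc1 | intermediate
11 | 4-[2,4,5-tris(benzyloxy)phenyl]-3-ethyl-4-hydroxy-2-methoxycyclobut-2-en-1-one (racemic) | CCC1=C(OC)C(=O)C1(O)c1cc(OCc2ccccc2)c(OCc2ccccc2)cc1OCc1ccccc1 | intermediate
12 | (E)-4-[2,4,5-tris(benzyloxy)phenyl]-3-ethyl-4-hydroxy-2-methoxybuta-1,3-dien-1-one (vinylketene, aryl cis to the ketene arm) | O=C=C(OC)/C(CC)=C(/O)c1cc(OCc2ccccc2)c(OCc2ccccc2)cc1OCc1ccccc1 | intermediate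
13 | 5,7,8-tris(benzyloxy)-3-ethyl-2-methoxynaphthalene-1,4-diol | CCc1c(OC)c(O)c2c(OCc3ccccc3)c(OCc3ccccc3)cc(OCc3ccccc3)c2c1O | intermediate
14 | 5,7,8-tris(benzyloxy)-3-ethyl-2-methoxynaphthalene-1,4-dione | CCC1=C(OC)C(=O)c2c(OCc3ccccc3)c(OCc3ccccc3)cc(OCc3ccccc3)c2C1=O | intermediate
15 | sodium 5,7,8-tris(benzyloxy)-3-ethyl-1,4-dioxo-1,4-dihydronaphthalen-2-olate | CCC1=C([O-])C(=O)c2c(OCc3ccccc3)c(OCc3ccccc3)cc(OCc3ccccc3)c2C1=O.[Na+] | intermediate
16 | 5,7,8-tris(benzyloxy)-3-ethyl-2-hydroxynaphthalene-1,4-dione | CCC1=C(O)C(=O)c2c(OCc3ccccc3)c(OCc3ccccc3)cc(OCc3ccccc3)c2C1=O | intermediate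
17 | 2,2′-[(2-iodobenzene-1,3-diyl)bis(oxy)]bis[N-(2,4,6-trimethylphenyl)propanamide] (C2-symmetric, enantiopure; configuration of 17–20 not encoded in the SMILES) | Ic1c(OC(C)C(=O)Nc2c(C)cc(C)cc2C)cccc1OC(C)C(=O)Nc1c(C)cc(C)cc1C | starting material
18 | diacetoxy-λ3-iodane of 17 | CC(=O)OI(OC(C)=O)c1c(OC(C)C(=O)Nc2c(C)cc(C)cc2C)cccc1OC(C)C(=O)Nc1c(C)cc(C)cc1C | intermediate
19 | bis(trifluoroacetoxy)-λ3-iodane of 17 | O=C(OI(OC(=O)C(F)(F)F)c1c(OC(C)C(=O)Nc2c(C)cc(C)cc2C)cccc1OC(C)C(=O)Nc1c(C)cc(C)cc1C)C(F)(F)F | intermediate
20 | λ3-iodane of 17 bearing two O2-bound quinonate ligands derived from 16 | CCC1=C(OI(OC2=C(CC)C(=O)c3c(OCc4ccccc4)cc(OCc4ccccc4)c(OCc4ccccc4)c3C2=O)c2c(OC(C)C(=O)Nc3c(C)cc(C)cc3C)cccc2OC(C)C(=O)Nc2c(C)cc(C)cc2C)C(=O)c2c(OCc3ccccc3)c(OCc3ccccc3)cc(OCc3ccccc3)c2C1=O | intermediate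
21 | (3S)-5,7,8-tris(benzyloxy)-3-ethyl-3-{[5,7,8-tris(benzyloxy)-3-ethyl-1,4-dioxo-1,4-dihydronaphthalen-2-yl]oxy}naphthalene-1,2,4(3H)-trione | CCC1=C(O[C@]2(CC)C(=O)C(=O)c3c(OCc4ccccc4)c(OCc4ccccc4)cc(OCc4ccccc4)c3C2=O)C(=O)c2c(OCc3ccccc3)c(OCc3ccccc3)cc(OCc3ccccc3)c2C1=O | intermediate
22 | (3S)-3-ethyl-3-[(3-ethyl-5,7,8-trihydroxy-1,4-dioxo-1,4-dihydronaphthalen-2-yl)oxy]-5,7,8-trihydroxynaphthalene-1,2,4(3H)-trione | CCC1=C(O[C@]2(CC)C(=O)C(=O)c3c(O)c(O)cc(O)c3C2=O)C(=O)c2c(O)c(O)cc(O)c2C1=O | target

## Step count and least certain steps

Total step count: 9. Longest linear sequence: 8 (steps 1–6, 8 and 9). Step 7 prepares the reagent on a side branch.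

**Step 8 (key step, proposed new method).**
- **What may go wrong.**
  - Poor facial selectivity, if the C–O bond forms after complete ligand dissociation or after iodine–oxygen homolysis to free oxyl radicals outside the chiral pocket.
  - Capture of the iodine-bound ligand by trifluoroacetate or traces of water in place of the second quinonate.
- **Fallback (known chemistry).**
  - It sets out from 16. Oxidation with PbO2 in CH2Cl2–AcOH, the established dimerisation of 3-alkyl-2-hydroxy-1,4-naphthoquinones, should give the racemic hexabenzyl ether F1.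
  - Preparative HPLC on a polysaccharide carbamate chiral phase separates F1 into 21 and the (R)-hexabenzyl ether F2.
  - F2 is recycled. Reduction with Na2S2O4 expels the quinonate from C3′, and exposure to air returns two molecules of 16.
  - The route is rejoined at 21.

**Step 7.**
- **What may go wrong.** The bis(trifluoroacetate) may hydrolyse to oxo-bridged oligomers or oxidise its own mesityl amide arms on concentration, because the weakly bound ligands make the iodine centre far more electrophilic than in the diacetate.
- **Fallback.**
  - It sets out from 18, isolated by evaporation, and from 15, isolated before the acidification in step 6.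
  - Two equivalents of 15 are combined with 18 (the enantiomer that leads to 21) in CH2Cl2–toluene at low temperature.
  - Sodium acetate precipitates. This both drives the ligand exchange and withdraws the competing acetate nucleophile, so ligand exchange by anion metathesis replaces exchange by acid.
  - The route is rejoined at 20. This fallback makes no compound outside the list.

**Step 4.**
- **What may go wrong.** Silyl migration to the neighbouring alkoxide, or ionisation at the aryl-bearing carbon. The electron-rich aryl group stabilises a cation there, and this would erase the order of substituents on the four-membered ring.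
- **Fallback.** It removes any transposition on an aryl-bearing intermediate and lets the innate carbonyl selectivity set the regiochemistry.
  - It sets out from 4. EtMgBr followed by aqueous HCl should give 3-ethyl-4-methoxycyclobut-3-ene-1,2-dione F3.
  - Commercial 3-bromo-4,5-dihydroxybenzaldehyde F4 is benzylated to 3,4-bis(benzyloxy)-5-bromobenzaldehyde F5.
  - Baeyer–Villiger oxidation of F5 with mCPBA gives 3,4-bis(benzyloxy)-5-bromophenyl formate F6, which is saponified to 3,4-bis(benzyloxy)-5-bromophenol F7.
  - Benzylation of F7 gives 1,2,5-tris(benzyloxy)-3-bromobenzene F8.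
  - Bromine–lithium exchange gives 2,3,5-tris(benzyloxy)phenyllithium F9. It attacks the carbonyl of F3 next to the methoxy-bearing carbon, which is not part of the vinylogous ester.
  - This gives 4-[2,3,5-tris(benzyloxy)phenyl]-2-ethyl-4-hydroxy-3-methoxycyclobut-2-en-1-one F10.
  - Thermolysis as in step 5 passes through the isomeric vinylketene F11 and closes on the single free ortho carbon.
  - The route is rejoined at 13.

**Step 9.**
- **What may go wrong.**
  - Loss of the bridge by chloride addition–elimination at C2 during prolonged Lewis-acid exposure, because the two non-chelated ethers at O7 and O7′ react more slowly than the four peri ethers.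
  - Benzyl transfer to C6 or C6′, if the cation trap is outrun.
- **Fallback.** It changes the order of events, so that no deprotection follows the formation of the sensitive bond.
  - It sets out from 16, which is debenzylated with BCl3 and C6HMe5 at the robust monomer stage to 3-ethyl-2,5,7,8-tetrahydroxynaphthalene-1,4-dione F12.
  - F12 is coupled with the appropriate enantiomer of 19 as in step 8. The price is competition by O7–H and C6.
  - The route is rejoined at 22.

## Further compounds

F1 | step 8 | racemic 5,7,8-tris(benzyloxy)-3-ethyl-3-{[5,7,8-tris(benzyloxy)-3-ethyl-1,4-dioxo-1,4-dihydronaphthalen-2-yl]oxy}naphthalene-1,2,4(3H)-trione | CCC1=C(OC2(CC)C(=O)C(=O)c3c(OCc4ccccc4)c(OCc4ccccc4)cc(OCc4ccccc4)c3C2=O)C(=O)c2c(OCc3ccccc3)c(OCc3ccccc3)cc(OCc3ccccc3)c2C1=O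
F2 | step 8 | (3R)-enantiomer of 21 | CCC1=C(O[C@@]2(CC)C(=O)C(=O)c3c(OCc4ccccc4)c(OCc4ccccc4)cc(OCc4ccccc4)c3C2=O)C(=O)c2c(OCc3ccccc3)c(OCc3ccccc3)cc(OCc3ccccc3)c2C1=O
F0 | step 7 | none | none
F3 | step 4 | 3-ethyl-4-methoxycyclobut-3-ene-1,2-dione | CCC1=C(OC)C(=O)C1=O
F4 | step 4 | 3-bromo-4,5-dihydroxybenzaldehyde | O=Cc1cc(O)c(O)c(Br)c1
F5 | step 4 | 3,4-bis(benzyloxy)-5-bromobenzaldehyde | O=Cc1cc(OCc2ccccc2)c(OCc2ccccc2)c(Br)c1
F6 | step 4 | 3,4-bis(benzyloxy)-5-bromophenyl formate | O=COc1cc(OCc2ccccc2)c(OCc2ccccc2)c(Br)c1
F7 | step 4 | 3,4-bis(benzyloxy)-5-bromophenol | Oc1cc(OCc2ccccc2)c(OCc2ccccc2)c(Br)c1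
F8 | step 4 | 1,2,5-tris(benzyloxy)-3-bromobenzene | Brc1cc(OCc2ccccc2)cc(OCc2ccccc2)c1OCc1ccccc1
F9 | step 4 | 2,3,5-tris(benzyloxy)phenyllithium | [Li]c1cc(OCc2ccccc2)cc(OCc2ccccc2)c1OCc1ccccc1
F10 | step 4 | 4-[2,3,5-tris(benzyloxy)phenyl]-2-ethyl-4-hydroxy-3-methoxycyclobut-2-en-1-one (racemic) | CCC1=C(OC)C(O)(c2cc(OCc3ccccc3)cc(OCc3ccccc3)c2OCc2ccccc2)C1=O
F11 | step 4 | 4-[2,3,5-tris(benzyloxy)phenyl]-2-ethyl-4-hydroxy-3-methoxybuta-1,3-dien-1-one (vinylketene, aryl cis to the ketene arm) | O=C=C(CC)/C(OC)=C(/O)c1cc(OCc2ccccc2)cc(OCc2ccccc2)c1OCc1ccccc1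
F12 | step 9 | 3-ethyl-2,5,7,8-tetrahydroxynaphthalene-1,4-dione | CCC1=C(O)C(=O)c2c(O)c(O)cc(O)c2C1=O
A1 | alternative 1 | (3S)-5,7,8-tris(benzyloxy)-3-ethyl-3-hydroxynaphthalene-1,2,4(3H)-trione | O[C@]1(CC)C(=O)C(=O)c2c(OCc3ccccc3)c(OCc3ccccc3)cc(OCc3ccccc3)c2C1=O
A2 | alternative 1 | 5,7,8-tris(benzyloxy)-2-chloro-3-ethylnaphthalene-1,4-dione | CCC1=C(Cl)C(=O)c2c(OCc3ccccc3)c(OCc3ccccc3)cc(OCc3ccccc3)c2C1=O
A3 | alternative 2 | racemic 5,7,8-tris(benzyloxy)-3-chloro-3-ethylnaphthalene-1,2,4(3H)-trione | CCC1(Cl)C(=O)C(=O)c2c(OCc3ccccc3)c(OCc3ccccc3)cc(OCc3ccccc3)c2C1=O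
A4 | alternative 3 | 5,7,8-tris(benzyloxy)-3-{[5,7,8-tris(benzyloxy)-3-ethyl-1,4-dioxo-1,4-dihydronaphthalen-2-yl]oxy}-2-hydroxynaphthalene-1,4-dione | CCC1=C(OC2=C(O)C(=O)c3c(OCc4ccccc4)c(OCc4ccccc4)cc(OCc4ccccc4)c3C2=O)C(=O)c2c(OCc3ccccc3)c(OCc3ccccc3)cc(OCc3ccccc3)c2C1=O
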